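The route rests on cutting the C3–C4 bond of ring C. Because the 4'-hydroxyl of ring B lies para to C1', C3 can be unveiled as the exocyclic carbon of a transient para-quinone methide, while a chiral triazolylidene turns the ring-A formyl carbon (the future C4) into an acyl anion equivalent. One operation therefore forms C3–C4, closes ring C, fixes the (S) configuration at C3 and hands back the free 4'-phenol. The substrate is a geranylated, 7-O-triisopropylsilylated ring-A salicylaldehyde whose O1 carries the C2–C3 unit as a racemic 4-hydroxy-2-methoxybenzyl p-tolyl sulfone; it is built by Stille geranylation and a Mitsunobu etherification.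

Key step: step 9

Assumption: the sense of induction of the triazolium catalyst on this new acceptor cannot be predicted with confidence. The (5aR,10bS) salt is written; its mirror image is used instead if a pilot run favours the (R)-ketone.

Design remarks (geranyl = (2E)-3,7-dimethylocta-2,6-dien-1-yl):
- The 7-O silyl group is triisopropylsilyl. Its bulk should resist silyl transfer to the 4'-phenoxide present in step 9 and the heat of step 3, and bifluoride still removes it.
- The O1–C2 bond is made from a 2-aryl-2-sulfonylethanol, so its position does not depend on the regiochemistry of opening an electron-rich styrene oxide.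
- The 4'-phenol stays allylated until the step before the cyclisation, so no quinone methide can form early.

Step 1
Reactants: 1 5-bromo-2,4-dihydroxybenzaldehyde
Product: 2 5-bromo-2-hydroxy-4-[(triisopropylsilyl)oxy]benzaldehyde
Conditions: TIPSCl (1.05 equiv), imidazole, CH2Cl2, 0 °C → rt
Reagents that add atoms: chlorotriisopropylsilane, CC(C)[Si](Cl)(C(C)C)C(C)C
Why: O-silylation of a phenol, expected at the more acidic and unencumbered 4-OH because the 2-OH is held in a hydrogen bond to the formyl group.

Step 2
Reactants: 3 geranyl bromide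
Product: 4 tributyl(geranyl)stannane
Conditions: Bu3SnH, LDA, THF, 0 °C; then 3, −78 °C → 0 °C
Reagents that add atoms: tributyltin hydride, CCCC[SnH](CCCC)CCCC
Why: SN2 alkylation of tributylstannyllithium by a primary allylic bromide at low temperature, which should give the linear allylstannane with the E-alkene untouched.

Step 3
Reactants: 2 5-bromo-2-hydroxy-4-[(triisopropylsilyl)oxy]benzaldehyde; 4 tributyl(geranyl)stannane
Product: 5 5-geranyl-2-hydroxy-4-[(triisopropylsilyl)oxy]benzaldehyde
Conditions: Pd(PPh3)4 (5 mol %), DMF, 90 °C, degassed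
Reagents that add atoms: none
Why: Stille cross-coupling of an aryl bromide with an allylic stannane under neutral, fluoride-free conditions, which should join the primary carbon of the stannane to C5 with the E-alkene retained and leave the phenol, aldehyde and aryl silyl ether untouched.

Step 4
Reactants: 6 4-hydroxy-2-methoxybenzaldehyde
Product: 7 4-(allyloxy)-2-methoxybenzaldehyde
Conditions: allyl bromide, K2CO3, acetone, 50 °C
Reagents that add atoms: allyl bromide, C=CCBr
Why: Williamson ether synthesis at the only acidic hydroxyl, giving an allyl ether that tolerates hydride, organolithium and Mitsunobu conditions and is later removed under palladium catalysis without base.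

Step 5
Reactants: 7 4-(allyloxy)-2-methoxybenzaldehyde; 8 sodium p-toluenesulfinate
Product: 10 4-(allyloxy)-2-methoxybenzyl p-tolyl sulfone, via benzylic alcohol 9 (not isolated)
Conditions: NaBH4, MeOH, 0 °C; then 8 (2 equiv), 2 M aq. HCl to pH 1–2, 0 °C → rt
Reagents that add atoms: none
Why: Borohydride reduction of the aldehyde followed by acid-promoted SN1 substitution of the 2,4-dialkoxybenzylic alcohol by the S-nucleophilic sulfinate through the stabilised benzylic cation, a standard entry to benzylic sulfones.

Step 6
Reactants: 10 4-(allyloxy)-2-methoxybenzyl p-tolyl sulfone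
Product: 11 rac-2-[4-(allyloxy)-2-methoxyphenyl]-2-(p-tolylsulfonyl)ethan-1-ol
Conditions: n-BuLi (1.05 equiv), THF, −78 °C; (CH2O)n, −78 °C → rt; sat. aq. NH4Cl
Reagents that add atoms: paraformaldehyde (as formaldehyde), C=O
Why: Hydroxymethylation of an α-sulfonyl carbanion with formaldehyde (the addition stage of a Julia-type sequence, stopped at the β-hydroxy sulfone); the new stereocentre is racemic and is erased in step 9.

Step 7
Reactants: 5 5-geranyl-2-hydroxy-4-[(triisopropylsilyl)oxy]benzaldehyde; 11 rac-2-[4-(allyloxy)-2-methoxyphenyl]-2-(p-tolylsulfonyl)ethan-1-ol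
Product: 12 rac-2-{2-[4-(allyloxy)-2-methoxyphenyl]-2-(p-tolylsulfonyl)ethoxy}-5-geranyl-4-[(triisopropylsilyl)oxy]benzaldehyde
Conditions: PPh3, DIAD, THF, 0 °C → rt
Reagents that add atoms: none
Why: Mitsunobu etherification of the acidic salicylaldehyde phenol with a primary alcohol under neutral conditions that spare the aryl silyl ether; if some activated alcohol eliminates to the vinyl sulfone, conjugate addition of the phenol leads to the same ether, so the O1–C2 connectivity is unambiguous.

Step 8
Reactants: 12 rac-2-{2-[4-(allyloxy)-2-methoxyphenyl]-2-(p-tolylsulfonyl)ethoxy}-5-geranyl-4-[(triisopropylsilyl)oxy]benzaldehyde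
Product: 13 rac-2-[2-(4-hydroxy-2-methoxyphenyl)-2-(p-tolylsulfonyl)ethoxy]-5-geranyl-4-[(triisopropylsilyl)oxy]benzaldehyde
Conditions: Pd(PPh3)4 (3 mol %), p-TolSO2H (1.5 equiv), CH2Cl2, rt
Reagents that add atoms: none
Why: Tsuji–Trost deallylation in which zerovalent palladium ionises the allyl aryl ether and the sulfinic acid traps the allyl fragment as a sulfone; the medium stays mildly acidic so the freed 4-hydroxybenzyl sulfone cannot yet lose sulfinate, and a sulfinic acid is preferred because carbon-acid scavengers would condense with the aldehyde and amines would start the elimination.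

Step 9
Reactants: 13 rac-2-[2-(4-hydroxy-2-methoxyphenyl)-2-(p-tolylsulfonyl)ethoxy]-5-geranyl-4-[(triisopropylsilyl)oxy]benzaldehyde
Product: 15 (3S)-6-geranyl-3-(4-hydroxy-2-methoxyphenyl)-7-[(triisopropylsilyl)oxy]chroman-4-one, via para-quinone methide aldehyde 14 (not isolated)
Conditions: (5aR,10bS)-2-(pentafluorophenyl)-5a,10b-dihydro-4H,6H-indeno[2,1-b][1,2,4]triazolo[4,3-d][1,4]oxazin-2-ium tetrafluoroborate (15 mol %), i-Pr2NEt (1.2 equiv, added over 6 h), toluene (0.02 M), 0 °C → 10 °C; AcOH quench at 0 °C
Reagents that add atoms: none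
Why: Proposed new method: the amine deprotonates the 4'-phenol of 13 and p-toluenesulfinate leaves in a 1,6-elimination to give quinone methide 14, while the triazolylidene adds to the ring-A formyl group and proton transfer gives the Breslow intermediate, whose nucleophilic carbon (C4) attacks the exocyclic carbon of 14 (C3) in a 1,6-addition that re-aromatises ring B to the 4'-phenoxide before the tetrahedral adduct collapses to the ketone and free carbene. The closest known reactions are the intramolecular asymmetric Stetter reaction of O-tethered salicylaldehydes to 3-substituted chroman-4-ones, carbene-catalysed 1,6-acylation of isolable para-quinone methides, and base-triggered release of quinone methides from hydroxybenzyl sulfones. Ring C closes in a 6-exo-trig mode, since the attacked C3=C1' bond lies outside the new ring. The C3 stereocentre is created in the C–C bond-forming event, not by protonation, and is controlled by the aminoindanol-fused triazolylidene, which shields one face of the Breslow intermediate and so selects one face of prochiral C3. The step needs enantioface selectivity and a preference for ring closure over tautomerisation of 14 to the styrenyl ether, oligomerisation and epimerisation: the O1–C2 tether makes the capture intramolecular, the 2'-methoxy group holds 14 in the E geometry (CH2O away from OMe), slow base addition keeps 14 scarce while reversible sulfinate re-addition stores it, and the product forms as the 4'-phenoxide, which disfavours enolisation at C3 under the weak amine base.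

Step 10
Reactants: 15 (3S)-6-geranyl-3-(4-hydroxy-2-methoxyphenyl)-7-[(triisopropylsilyl)oxy]chroman-4-one
Product: 16 (3S)-6-geranyl-7-hydroxy-3-(4-hydroxy-2-methoxyphenyl)chroman-4-one (CNP0292854.1)
Conditions: KHF2 (2.5 equiv), MeOH, rt; neutral work-up
Reagents that add atoms: none
Why: Bifluoride cleavage of a phenolic silyl ether in methanol, a weakly acidic medium in which the base-labile C3 stereocentre should not enolise and the geranyl chain should not cyclise.

Compound list
1 | 5-bromo-2,4-dihydroxybenzaldehyde | O=Cc1cc(Br)c(O)cc1O | starting material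
2 | 5-bromo-2-hydroxy-4-[(triisopropylsilyl)oxy]benzaldehyde | O=Cc1cc(Br)c(O[Si](C(C)C)(C(C)C)C(C)C)cc1O | intermediate
3 | geranyl bromide, (2E)-1-bromo-3,7-dimethylocta-2,6-diene | CC(C)=CCC/C(C)=C/CBr | starting material
4 | tributyl[(2E)-3,7-dimethylocta-2,6-dien-1-yl]stannane | CCCC[Sn](CCCC)(CCCC)C/C=C(\C)CCC=C(C)C | intermediate
5 | 5-[(2E)-3,7-dimethylocta-2,6-dien-1-yl]-2-hydroxy-4-[(triisopropylsilyl)oxy]benzaldehyde | O=Cc1cc(C/C=C(\C)CCC=C(C)C)c(O[Si](C(C)C)(C(C)C)C(C)C)cc1O | intermediate
6 | 4-hydroxy-2-methoxybenzaldehyde | COc1cc(O)ccc1C=O | starting material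
7 | 4-(allyloxy)-2-methoxybenzaldehyde | COc1cc(OCC=C)ccc1C=O | intermediate
8 | sodium p-toluenesulfinate | Cc1ccc(S(=O)[O-])cc1.[Na+] | starting material
9 | [4-(allyloxy)-2-methoxyphenyl]methanol (not isolated) | COc1cc(OCC=C)ccc1CO | intermediate
10 | 4-(allyloxy)-2-methoxybenzyl p-tolyl sulfone | COc1cc(OCC=C)ccc1CS(=O)(=O)c1ccc(C)cc1 | intermediate
11 | rac-2-[4-(allyloxy)-2-methoxyphenyl]-2-(p-tolylsulfonyl)ethan-1-ol | COc1cc(OCC=C)ccc1C(CO)S(=O)(=O)c1ccc(C)cc1 | intermediate
12 | rac-2-{2-[4-(allyloxy)-2-methoxyphenyl]-2-(p-tolylsulfonyl)ethoxy}-5-[(2E)-3,7-dimethylocta-2,6-dien-1-yl]-4-[(triisopropylsilyl)oxy]benzaldehyde | O=Cc1cc(C/C=C(\C)CCC=C(C)C)c(O[Si](C(C)C)(C(C)C)C(C)C)cc1OCC(c1ccc(OCC=C)cc1OC)S(=O)(=O)c1ccc(C)cc1 | intermediate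
13 | rac-2-[2-(4-hydroxy-2-methoxyphenyl)-2-(p-tolylsulfonyl)ethoxy]-5-[(2E)-3,7-dimethylocta-2,6-dien-1-yl]-4-[(triisopropylsilyl)oxy]benzaldehyde (key-step precursor) | O=Cc1cc(C/C=C(\C)CCC=C(C)C)c(O[Si](C(C)C)(C(C)C)C(C)C)cc1OCC(c1ccc(O)cc1OC)S(=O)(=O)c1ccc(C)cc1 | intermediate
14 | 5-[(2E)-3,7-dimethylocta-2,6-dien-1-yl]-2-{(2E)-2-(2-methoxy-4-oxocyclohexa-2,5-dien-1-ylidene)ethoxy}-4-[(triisopropylsilyl)oxy]benzaldehyde (para-quinone methide, not isolated) | O=Cc1cc(C/C=C(\C)CCC=C(C)C)c(O[Si](C(C)C)(C(C)C)C(C)C)cc1OC/C=C1\C=CC(=O)C=C1OC | intermediate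
15 | (3S)-6-[(2E)-3,7-dimethylocta-2,6-dien-1-yl]-3-(4-hydroxy-2-methoxyphenyl)-7-[(triisopropylsilyl)oxy]-2,3-dihydro-4H-chromen-4-one | COc1cc(O)ccc1[C@H]1COc2cc(O[Si](C(C)C)(C(C)C)C(C)C)c(C/C=C(\C)CCC=C(C)C)cc2C1=O | intermediate
16 | (3S)-6-[(2E)-3,7-dimethylocta-2,6-dien-1-yl]-7-hydroxy-3-(4-hydroxy-2-methoxyphenyl)-2,3-dihydro-4H-chromen-4-one | COc1cc(O)ccc1[C@H]1COc2cc(O)c(C/C=C(\C)CCC=C(C)C)cc2C1=O | target

Total step count: 10.
Longest linear sequence: 7 steps (steps 4 to 10, from 6).

Steps most likely to fail

1. Step 9. The quinone methide may tautomerise to the styrenyl ether or oligomerise faster than the carbene closes the ring. The carbene may be tied up by adding to the quinone methide itself. Facial selectivity may be poor, or the amine may epimerise C3 after closure.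
Fallback (known chemistry; ring C is closed by a sulfonyl carbanion and the stereocentre is obtained by separation): it sets out from 12, whose 4'-phenol is still allylated so that no quinone methide can arise. LiHMDS in THF at −78 °C should give the α-sulfonyl carbanion, which adds to the ring-A aldehyde in a six-membered aldol-type closure to the 3-sulfonylchroman-4-ol F1. Dess–Martin oxidation then gives the 3-sulfonylchroman-4-one F2. SmI2 in THF–MeOH at −78 °C removes the sulfonyl group (reductive desulfonylation of a β-keto sulfone) and gives the racemic O-allyl isoflavanone F3. Deallylation under the conditions of step 8 gives the racemic silyl ether F4. Preparative chromatography on a chiral stationary phase separates 15 from the (R)-enantiomer F5, which is racemised with catalytic DBU back to F4 and recycled. The fallback rejoins the route at 15.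

2. Step 7. The activated β-sulfonyl alcohol may undergo β-elimination instead of substitution, and the vinyl sulfone so formed may not be recaptured by the phenol under the neutral conditions.
Fallback (elimination made deliberate, ether formed by conjugate addition): it sets out from 11. MsCl and Et3N in CH2Cl2 convert it through the mesylate F6 (not isolated) into the α-aryl vinyl sulfone F7. Oxa-Michael addition of phenol 5 under catalytic DBU or PBu3 in MeCN then gives 12, where the route is rejoined.

3. Step 3. Oxidative addition into the electron-rich, ortho-silyloxy aryl bromide may be sluggish, and transfer of the allyl group may occur with allylic transposition or loss of the E-geometry.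
Fallback (polarity of the coupling reversed, no tin): it sets out from 2. Miyaura borylation (B2pin2, PdCl2(dppf), KOAc, dioxane, 80 °C) gives the aryl pinacol boronate F8. Suzuki–Miyaura allylation with geranyl bromide 3 (Pd(PPh3)4, anhydrous K3PO4, THF, 50 °C) should couple at the primary allylic carbon with the E-alkene retained and gives 5, where the route is rejoined.

Further compounds
F1 | step 9 | 3-[4-(allyloxy)-2-methoxyphenyl]-6-geranyl-3-(p-tolylsulfonyl)-7-[(triisopropylsilyl)oxy]chroman-4-ol (racemic, diastereomer mixture) | COc1cc(OCC=C)ccc1C1(S(=O)(=O)c2ccc(C)cc2)COc2cc(O[Si](C(C)C)(C(C)C)C(C)C)c(C/C=C(\C)CCC=C(C)C)cc2C1O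
F2 | step 9 | rac-3-[4-(allyloxy)-2-methoxyphenyl]-6-geranyl-3-(p-tolylsulfonyl)-7-[(triisopropylsilyl)oxy]chroman-4-one | COc1cc(OCC=C)ccc1C1(S(=O)(=O)c2ccc(C)cc2)COc2cc(O[Si](C(C)C)(C(C)C)C(C)C)c(C/C=C(\C)CCC=C(C)C)cc2C1=O
F3 | step 9 | rac-3-[4-(allyloxy)-2-methoxyphenyl]-6-geranyl-7-[(triisopropylsilyl)oxy]chroman-4-one | COc1cc(OCC=C)ccc1C1COc2cc(O[Si](C(C)C)(C(C)C)C(C)C)c(C/C=C(\C)CCC=C(C)C)cc2C1=O
F4 | step 9 | rac-6-geranyl-3-(4-hydroxy-2-methoxyphenyl)-7-[(triisopropylsilyl)oxy]chroman-4-one | COc1cc(O)ccc1C1COc2cc(O[Si](C(C)C)(C(C)C)C(C)C)c(C/C=C(\C)CCC=C(C)C)cc2C1=O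
F5 | step 9 | (3R)-6-geranyl-3-(4-hydroxy-2-methoxyphenyl)-7-[(triisopropylsilyl)oxy]chroman-4-one | COc1cc(O)ccc1[C@@H]1COc2cc(O[Si](C(C)C)(C(C)C)C(C)C)c(C/C=C(\C)CCC=C(C)C)cc2C1=O
F6 | step 7 | rac-2-[4-(allyloxy)-2-methoxyphenyl]-2-(p-tolylsulfonyl)ethyl methanesulfonate | COc1cc(OCC=C)ccc1C(COS(C)(=O)=O)S(=O)(=O)c1ccc(C)cc1
F7 | step 7 | 4-(allyloxy)-2-methoxy-1-[1-(p-tolylsulfonyl)ethenyl]benzene | COc1cc(OCC=C)ccc1C(=C)S(=O)(=O)c1ccc(C)cc1
F8 | step 3 | 2-hydroxy-5-(4,4,5,5-tetramethyl-1,3,2-dioxaborolan-2-yl)-4-[(triisopropylsilyl)oxy]benzaldehyde | O=Cc1cc(B2OC(C)(C)C(C)(C)O2)c(O[Si](C(C)C)(C(C)C)C(C)C)cc1O
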